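## Retrosynthetic overview

- Gentiside F is the 2,3-dihydroxybenzoate ester of (S)-16-methyloctadecan-1-ol. It is disconnected at the ester into commercial 2,3-dihydroxybenzoic acid and that alcohol.
- The alcohol comes from hydrogenation of an internal alkyne. The alkyne is made by alkylating (S)-4-methylhex-1-yne with commercial 12-bromododecan-1-ol.
- (S)-4-Methylhex-1-yne is a one-carbon homologation (Ohira–Bestmann) of (S)-3-methylpentanal.
- The only stereocenter is set by organocatalytic transfer hydrogenation of 3-methylpent-2-enal, which is made from 2-butanone by HWE olefination and DIBAL reduction.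
- No rings are formed; the only ring is the purchased benzoic acid.

Assumptions:
- The alkyl chain has 15 CH2 groups between O and the stereocenter (C26H44O4).
- The HWE-derived enal is an E/Z mixture.
- The (S)-TRIP anion is assumed to give the (S)-aldehyde. If the opposite hand is observed, the (R)-TRIP salt is used.

## Route

**Step 1**
Reactants: **1** butan-2-one; **2** diethyl (cyanomethyl)phosphonate
Product: **3** 3-methylpent-2-enenitrile (E/Z mixture)
Conditions: NaH, THF, 0 °C → rt, 12 h
Reagents that add atoms: none
Why: Horner–Wadsworth–Emmons olefination of a simple ketone with a stabilized phosphonate carbanion installs the trisubstituted C=C; no stereocenter is formed here.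

**Step 2**
Reactants: **3** 3-methylpent-2-enenitrile
Product: **4** 3-methylpent-2-enal (E/Z mixture)
Conditions: i-Bu2AlH (1.1 equiv), CH2Cl2/hexane, –78 °C → 0 °C; then aq. H2SO4 or Rochelle salt workup
Reagents that add atoms: water, O (hydrolyzes the aluminium imine and supplies the carbonyl oxygen)
Why: DIBAL reduction of an α,β-unsaturated nitrile stops at the N-aluminium imine, which is hydrolyzed on workup, so the enal is not over-reduced to the allylic alcohol.

**Step 3**
Reactants: **4** 3-methylpent-2-enal (E/Z); **5** di-tert-butyl 2,6-dimethyl-1,4-dihydropyridine-3,5-dicarboxylate (Hantzsch ester, 1.2 equiv); **6** dibenzylammonium (S)-TRIP phosphate (10 mol%)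
Product: **7** (S)-3-methylpentanal
Conditions: **6** (10 mol%), **5** (1.2 equiv), MTBE, 40 °C, 48 h, sealed vial; pentane/silica plug workup, product kept as a pentane solution
Reagents that add atoms: none (only hydride and H+ are transferred)
Why: Proposed new method: the reaction is iminium/ACDC transfer hydrogenation applied to a β-ethyl-β-methyl enal, where the two β-substituents differ by only one CH2, a case not shown before (known cases are Me vs aryl, or Me vs a longer chain as in citral → citronellal). The enal condenses with the ammonium to give an iminium ion paired with the bulky chiral phosphate. E/Z iminium interconversion is faster than hydride transfer, so the mixture funnels (Curtin–Hammett) through the geometry that places Et anti to nitrogen, and the chiral pocket delivers hydride from the Hantzsch ester to one β-face. The closest known reaction is the List/MacMillan organocatalytic transfer hydrogenation of β,β-disubstituted enals.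

**Step 4**
Reactants: **7** (S)-3-methylpentanal; **8** dimethyl (1-diazo-2-oxopropyl)phosphonate (Bestmann–Ohira reagent, 1.5 equiv)
Product: **9** (S)-4-methylhex-1-yne
Conditions: K2CO3 (2 equiv), MeOH/THF, 0 °C → rt, 12 h; pentane extraction, isolated and carried as a pentane solution (volatile)
Reagents that add atoms: Bestmann–Ohira reagent, COP(=O)(OC)C(=[N+]=[N-])C(C)=O (its diazo carbon becomes the terminal alkyne carbon)
Why: Ohira–Bestmann homologation converts an aldehyde to a terminal alkyne under mild base, and the β-stereocenter cannot epimerize.

**Step 5**
Reactants: **9** (S)-4-methylhex-1-yne; **10** 12-bromododecan-1-ol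
Product: **11** (S)-16-methyloctadec-13-yn-1-ol
Conditions: **9** (1.3 equiv) + n-BuLi (1.25 equiv), THF, –78 → 0 °C; add the lithium alkoxide of **10** (from 1.0 equiv n-BuLi, –78 °C); DMPU (25% v/v), 0 °C → 50 °C, 24 h
Reagents that add atoms: none
Why: SN2 alkylation of a lithium acetylide with a primary bromide in a dipolar aprotic co-solvent builds the C12–C13 bond. Pre-forming the alkoxide protects the OH without extra steps, and the remote stereocenter is untouched.

**Step 6**
Reactants: **11** (S)-16-methyloctadec-13-yn-1-ol
Product: **12** (S)-16-methyloctadecan-1-ol
Conditions: H2 (3 atm), 10% Pd/C, EtOAc, rt, 12 h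
Reagents that add atoms: none (H2 adds only hydrogen)
Why: Catalytic hydrogenation saturates the alkyne. The stereocenter is homopropargylic and sp3, so it is not epimerized, and H2 pressure suppresses alkene migration toward C16.

**Step 7**
Reactants: **12** (S)-16-methyloctadecan-1-ol; **13** 2,3-dihydroxybenzoic acid (1.5 equiv)
Product: **14** gentiside F, (S)-16-methyloctadecyl 2,3-dihydroxybenzoate
Conditions: p-TsOH·H2O (10 mol%), toluene, Dean–Stark, reflux, N2, 20 h
Reagents that add atoms: none (the acid and alcohol supply all atoms; TsOH is catalytic)
Why: Fischer esterification acylates only the carboxylic acid, since the phenols are poor nucleophiles under acid catalysis. The remote stereocenter is unaffected.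

## Compound list

1 | butan-2-one | CCC(C)=O | starting material
2 | diethyl (cyanomethyl)phosphonate | CCOP(=O)(CC#N)OCC | starting material
3 | 3-methylpent-2-enenitrile (E/Z) | CCC(C)=CC#N | intermediate
4 | 3-methylpent-2-enal (E/Z) | CCC(C)=CC=O | intermediate
5 | di-tert-butyl Hantzsch ester | CC1=C(CC(=C(N1)C)C(=O)OC(C)(C)C)C(=O)OC(C)(C)C | starting material (reagent)
6 | dibenzylammonium (S)-TRIP phosphate (axial (S) configuration not encoded) | c1ccccc1C[NH2+]Cc1ccccc1.[O-]P1(=O)Oc2c(-c3c(C(C)C)cc(C(C)C)cc3C(C)C)cc3ccccc3c2-c2c(O1)c(-c1c(C(C)C)cc(C(C)C)cc1C(C)C)cc1ccccc21 | starting material (catalyst)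
7 | (S)-3-methylpentanal | CC[C@H](C)CC=O | intermediate
8 | dimethyl (1-diazo-2-oxopropyl)phosphonate | COP(=O)(OC)C(=[N+]=[N-])C(C)=O | starting material
9 | (S)-4-methylhex-1-yne | CC[C@H](C)CC#C | intermediate
10 | 12-bromododecan-1-ol | BrCCCCCCCCCCCCO | starting material
11 | (S)-16-methyloctadec-13-yn-1-ol | OCCCCCCCCCCCCC#CC[C@@H](C)CC | intermediate
12 | (S)-16-methyloctadecan-1-ol | CC[C@H](C)CCCCCCCCCCCCCCCO | intermediate
13 | 2,3-dihydroxybenzoic acid | OC(=O)c1cccc(O)c1O | starting material
14 | gentiside F, (S)-16-methyloctadecyl 2,3-dihydroxybenzoate | CC[C@H](C)CCCCCCCCCCCCCCCOC(=O)c1cccc(O)c1O | target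

## Totals

Total steps: 7. Longest linear sequence: 7 (1 → 3 → 4 → 7 → 9 → 11 → 12 → 14).

## Three steps most likely to fail

1. **Step 3 (proposed new method).** Discriminating Me from Et may give modest ee, and the E/Z funneling may be incomplete.
   - Fallback (known chemistry, different approach): skip steps 1–4 and make **9** by alkylating lithium acetylide–ethylenediamine with commercial (S)-1-bromo-2-methylbutane in DMSO. This gives (S)-4-methylhex-1-yne with the stereocenter untouched.
2. **Step 5.** The alkoxide may compete as an O-nucleophile, or the acetylide may eliminate HBr from the bromide.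
   - Fallback: build the chain by Wittig instead. React **7** with the ylide from (13-(THP-oxy)tridecyl)triphenylphosphonium bromide (made from brassylic acid by LiAlH4, HBr, PPh3, then DHP). Then hydrogenate the alkene and remove the THP group.
3. **Step 7.** The unprotected catechol may oxidize, or the acid may be sluggish or oligomerize.
   - Fallback: esterify with 2,3-bis(benzyloxy)benzoic acid (from methyl 2,3-dihydroxybenzoate by BnBr/K2CO3, then LiOH) using EDC/DMAP. Then remove the benzyl groups with H2, Pd/C.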